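## Structural features

Lepidine C is an unsymmetrical diaryl ether. Ring A is a 1,2,4-trisubstituted benzene with the ether oxygen at C1, an imidazol-2-ylmethyl arm (methylene Ca) at C2 and a methoxy group at C4. Ring B is a 1,3-disubstituted benzene that carries the same oxygen at C1' and a second imidazol-2-ylmethyl arm (methylene Cb) at C3'. Both heterocycles are N-unsubstituted imidazoles joined through C2, so the molecule has four rings and no stereocentre, and no neighbouring stereocentres have to be related. The fragile sites are the two imidazole N–H groups (acidic, nucleophilic, metal-binding) and the two methylenes, each weakly acidic and oxidisable because it lies between an arene and an amidine-type carbon; the diaryl ether and the methyl ether are robust. The real difficulty is placement: two identical arms sit in different environments, and on ring A the arm must stand ortho to the aryloxy group and meta to the methoxy group, a pattern that electrophilic substitution of a 4-aryloxyanisole would not give because the methoxy group directs to its own ortho positions. The key step uses the fact that C1 and C2 of ring A are neighbours and are therefore the two carbons of the triple bond of 4-methoxybenzyne, so a nucleophile can make the O–C1 bond and an electrophile the C2–Ca bond in one operation. Because the electrophile is an aldehyde, Ca emerges with an oxygen on it, and the route must end with a benzylic C–O cleavage while the N–H groups stay masked until the last step.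

## Logic of the disconnections

17 to 16. No skeletal bond is cut; the two N–H bonds of 17 are traced back to the two N–CH2 aminal bonds of 16. Free N–H groups would quench a carbanion and would be arylated by 12, so they have to stay masked through every earlier step. The gain is that all earlier intermediates are neutral and lipophilic, and 16 is a convenient last point for chromatography before the polar target. The forward step must hydrolyse two aminals in acid without harming the diaryl ether or the methyl ether.

16 to 14 (through 15). Again no skeletal bond is cut; the Ca–H bond of 16 is traced back to the Ca–O bond of 14. The hydroxyl group is the footprint of a carbonyl electrophile, and the gain is that Ca becomes a carbon that an aryl anion can reach. The forward step must cleave one benzylic C–O bond next to an imidazole while both SEM groups stay on. Acylation to 15 makes this bond labile enough for hydrogenolysis in a weakly acidic medium.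

14 to 7, 9 and 10 (through 11, 12 and 13). The O–C1 and C2–Ca bonds are cut together. C1 and C2 are adjacent, so they map onto the two carbons of the strained triple bond of 12, which 10 releases; the oxygen nucleophile is 11, made from 7, and the carbon electrophile is 9. Ring A is bought intact, and the target falls into three fragments of similar size joined in one convergent operation. The forward step demands that 11 adds at C1 and not at C2, that 13 meets 9 before it meets a proton, and that no imidazole nitrogen competes for 12.

7 to 6. The Cb–H bond is traced back to an acetoxy-bearing carbon and the phenol O–H to its benzyl ether, both being benzylic C–O bonds. The acetate makes the Cb–O bond cleavable under near-neutral conditions, where the SEM group needed in the key step survives, and one hydrogenolysis then serves two purposes. The demand is a C–O hydrogenolysis next to a basic heterocycle.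

6 to 2 and 3 (through 4 and 5). The Cb–C2(imidazole) bond is cut. C2 of an N-protected imidazole is its natural carbanion site (4), and 3 is a commercial aldehyde with the phenol already masked. Acylating 5 in the same flask avoids a separate activation step. The forward step needs clean C2 lithiation and a non-enolisable aldehyde, and both are present.

2 to 1. The N–CH2 bond of the aminal is cut, leading to the commodity heterocycle 1. The SEM group is chosen because it directs lithiation to C2, survives organolithium reagents, hydrogenolysis and fluoride at room temperature, and is removed by acid at the end.

9 to 8. The N–CH2 bond of the aminal is cut, leading to the commercial aldehyde 8. The formyl group is bought with the ring, so no second organometallic step is needed, and the same alkylating agent serves both heterocycles. The forward step needs N-alkylation without attack on the formyl group; the anion of 8 is symmetrical, so only one N-alkyl product can form.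

## Other disconnections considered

Alternative 1: Ring A itself is cut at C1–C6, C5–C4 and C4–C3 and assembled by a Dötz benzannulation. The pentacarbonylchromium aryloxy(alkenyl)carbene complex A1 would be heated with ethyne A2; alkyne insertion, insertion of one carbonyl ligand to a vinylketene, 6π-electrocyclisation and tautomerisation should give the 4-aryloxyphenol A3. O-Methylation, unmasking of the two acetals and a double Debus–Radziszewski imidazole synthesis would then lead to 17.
- In favour: the mechanism fixes the substitution pattern of ring A (oxygens para, arm ortho to the aryloxy group), so on regiochemistry it is better than the chosen plan. It needs no N-protecting group and no benzylic deoxygenation, and the benzannulation is a known reaction type, whereas the chosen key step is not.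
- Against: aryloxy carbene complexes such as A1 are reached only by the indirect acylmetalate and exchange route and are more labile than alkoxy ones. A stoichiometric amount of chromium is consumed, and the parent alkyne A2 is prone to multiple insertion. The end-game asks two enolisable aldehyde groups, set free from the acetals of A3, to undergo a multicomponent condensation twice.
- Comparison: structurally it builds an arene that the chosen plan simply buys. Mechanistically it rests on a known process and is the better of the two on that point. On step economy it is longer, at about eight steps against seven.

Alternative 2: Four bonds are cut, C2–Ca, Ca–C2(imidazole), C3'–Cb and Cb–C2(imidazole), so that both methylenes enter as carbon monoxide A6. The diiodide A4, two equivalents of the stannane A5 and A6 with PdCl2(PPh3)2 would give the diketone A7. Each C–I bond adds oxidatively to zerovalent palladium, A6 inserts to give an aroylpalladium species, and transmetalation and reductive elimination follow. A double Wolff–Kishner reduction and SEM removal would complete the synthesis.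
- In favour: both arms are installed in one flask. The regiochemistry is fixed by A4 and the reaction class is established, so on both points it is better than the chosen plan. The ketones of A7 also carry no stereocentre.
- Against: A4 is not trivial, because direct iodination would go ortho to the methoxy group, so a sequence of SNAr, nitro reduction and Sandmeyer iodination of about three steps is needed. 2-Stannylazoles such as A5 are prone to protodestannylation and to direct coupling without A6, especially at the hindered position ortho to the aryloxy group. Two equivalents of A5 and the toxic gas A6 are used. Two hindered di(hetero)aryl ketones must be reduced, where the chosen plan has one carbinol.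
- Comparison: structurally it equals the chosen plan in its use of SEM protection and in needing a late reduction. Mechanistically it is the safer of the two. On step economy it is no shorter, at about eight steps against seven.

Alternative 3: The Ca–C2 and Cb–C2 bonds and one C2–N bond of each heterocycle are cut. The bis(benzyl chloride) A8, two equivalents of tert-octyl isocyanide A9 and two of aminoacetaldehyde dimethyl acetal A10 with Pd(OAc)2, 1,1'-bis(diphenylphosphino)ferrocene and Cs2CO3 would give the bis-amidine A11. Each C–Cl bond adds oxidatively to zerovalent palladium, A9 inserts into the benzyl–palladium bond to give an imidoyl complex of divalent palladium, and A10 is captured. Acid would then close both imidazoles with loss of the tert-octyl groups.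
- In favour: the methylenes are at the right oxidation level from the start, no N-protecting group is used and the regiochemistry is defined by A8, so on all three points it is better than the chosen plan. A8 should be reachable in three steps by an SNAr between two commercial benzaldehydes, reduction and chlorination. The whole route would then be about five steps, two fewer than the chosen plan, so it is also better on step economy.
- Against: imidoylative amidine formation is established for aryl halides. A benzyl chloride such as A8 can alkylate the primary amine A10 directly without any catalyst, the imidoyl intermediate carries alpha hydrogens and can tautomerise, and double insertion of A9 is possible. The coupling must also succeed twice on one molecule, once at an ortho-substituted benzylic site.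
- Comparison: structurally it is the simpler plan, since it needs neither protection nor deoxygenation. Mechanistically it extends a known multicomponent process to a new substrate class, as the chosen plan does, so the risk is of similar size. Its likely failure mode destroys the substrate, whereas the main weakness of the chosen plan, modest regiocontrol, costs material but not the route.

Key step: step 5

Remarks on the chemistry: SEM stands for the [2-(trimethylsilyl)ethoxy]methyl group. Ca of compounds 14 and 15 is a stereocentre formed without control; both are carried as racemates and Ca becomes a methylene in step 6, so the target, which has no stereocentre, is unaffected.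

## Route

Step 1
Reactants: 1 imidazole
Product: 2 1-{[2-(trimethylsilyl)ethoxy]methyl}-1H-imidazole (1-SEM-imidazole)
Conditions: NaH, THF, 0 °C; SEMCl, 0 °C → rt
Reagents that add atoms: 2-(trimethylsilyl)ethoxymethyl chloride (SEMCl), C[Si](C)(C)CCOCCl
Why: The sodium imidazolide is alkylated on nitrogen by the reactive chloromethyl ether (SN2 N-alkylation); the anion is symmetrical, so only one product can form.

Step 2
Reactants: 2 1-SEM-imidazole; 3 3-(benzyloxy)benzaldehyde
Product: 6 [3-(benzyloxy)phenyl](1-SEM-1H-imidazol-2-yl)methyl acetate (racemic), via 2-lithio-1-SEM-imidazole 4 (not isolated), via lithium alkoxide 5 (not isolated)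
Conditions: n-BuLi, THF, −78 °C; 3, −78 °C; Ac2O, −78 °C → rt
Reagents that add atoms: acetic anhydride, CC(=O)OC(C)=O
Why: Directed lithiation takes place at C2, the most acidic ring position between the two nitrogens, and the organolithium adds 1,2 to the non-enolisable aldehyde; the lithium alkoxide is O-acylated in the same flask. The carbinol carbon is formed as a racemate without control and becomes a methylene in step 3.

Step 3
Reactants: 6 [3-(benzyloxy)phenyl](1-SEM-1H-imidazol-2-yl)methyl acetate
Product: 7 3-[(1-SEM-1H-imidazol-2-yl)methyl]phenol
Conditions: H2 (3 bar), 10% Pd/C, EtOH–AcOH (10:1), rt
Reagents that add atoms: none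
Why: Catalytic hydrogenolysis cleaves both benzylic C–O bonds, the benzyl ether and the doubly activated acetate, in one operation. The acetate leaves without strong acid, so the acid-labile SEM aminal survives, and the acetic acid keeps the basic nitrogen from blocking the catalyst.

Step 4
Reactants: 8 1H-imidazole-2-carbaldehyde
Product: 9 1-SEM-1H-imidazole-2-carbaldehyde
Conditions: NaH, THF, 0 °C; SEMCl, 0 °C → rt
Reagents that add atoms: 2-(trimethylsilyl)ethoxymethyl chloride (SEMCl), C[Si](C)(C)CCOCCl
Why: The acidic N–H of the 2-formylimidazole is deprotonated and the sodium salt is alkylated on nitrogen by the chloromethyl ether (SN2 N-alkylation). The two ring nitrogens of the anion are equivalent, so one product forms, and the non-enolisable formyl group is not touched.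

Step 5
Reactants: 7 3-[(1-SEM-1H-imidazol-2-yl)methyl]phenol; 9 1-SEM-1H-imidazole-2-carbaldehyde; 10 4-methoxy-2-(trimethylsilyl)phenyl trifluoromethanesulfonate
Product: 14 [5-methoxy-2-(3-{[1-SEM-1H-imidazol-2-yl]methyl}phenoxy)phenyl](1-SEM-1H-imidazol-2-yl)methanol (racemic), via potassium phenoxide 11 (not isolated), via 4-methoxybenzyne 12 (not isolated), via aryl anion 13 (not isolated)
Conditions: KH (1.0 equiv), THF, 0 °C; 9 (3 equiv), KF, 18-crown-6; 10 (1.3 equiv) added slowly, 0 °C → rt; H2O
Reagents that add atoms: none
Why: Proposed new method: Fluoride attacks the silicon of 10 and triflate leaves, releasing aryne 12; the crown-ether-separated phenoxide 11 adds to the strained triple bond at C1, and the aryl anion 13 left at C2 attacks the formyl group of 9, so O–C1 and C2–Ca form in one operation and the potassium alkoxide of 14 is protonated on work-up. The closest known reaction type is the three-component aryne coupling in which a heteroatom nucleophile adds and the aryl anion is trapped by an aldehyde, a ketone or CO2, together with the intramolecular case in which a phenoxide with an ortho carbonyl group adds to an aryne and the anion closes onto that carbonyl; the untested element is the intermolecular pairing of a phenoxide with a separate aldehyde. No ring is closed. Ca becomes a stereocentre with no controlling element, so 14 should form as the racemate, which does not matter because step 6 turns Ca into a methylene. The step needs phenoxide attack at C1, para to the methoxy group, which puts the developing charge at C2, meta to the inductively withdrawing methoxy oxygen; this bias is weak, so the isomer from attack at C2 must be expected as well and removed by chromatography. Against premature protonation, the flask holds no O–H or N–H group (KH leaves only H2, and THF replaces the more acidic acetonitrile), and 9, an electron-poor non-enolisable aldehyde, is present in threefold excess to outrun the weakly acidic benzylic methylene of the ring B arm. The anionic phenoxide should outcompete the neutral, 2-substituted imidazole nitrogens for 12, and slow release of 12 keeps the product alkoxide from being arylated.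

Step 6
Reactants: 14 [5-methoxy-2-(3-{[1-SEM-1H-imidazol-2-yl]methyl}phenoxy)phenyl](1-SEM-1H-imidazol-2-yl)methanol
Product: 16 2-{[5-methoxy-2-(3-{[1-SEM-1H-imidazol-2-yl]methyl}phenoxy)phenyl]methyl}-1-SEM-1H-imidazole (bis-SEM-protected target), via acetate 15 (not isolated)
Conditions: Ac2O, Et3N, DMAP (cat.), EtOAc, rt; EtOH; then AcOH, 10% Pd/C, H2 (3 bar), rt
Reagents that add atoms: none
Why: DMAP-catalysed O-acylation turns the carbinol into acetate 15, and catalytic hydrogenolysis then cleaves its doubly activated benzylic C–O bond, the same tactic that serves Cb in step 3. The medium stays only weakly acidic, so both SEM aminals, the diaryl ether and the methyl ether survive. Ca ceases to be a stereocentre.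

Step 7
Reactants: 16 2-{[5-methoxy-2-(3-{[1-SEM-1H-imidazol-2-yl]methyl}phenoxy)phenyl]methyl}-1-SEM-1H-imidazole
Product: 17 lepidine C
Conditions: 3 M HCl, EtOH, reflux; aq. NH3
Reagents that add atoms: none
Why: Hot ethanolic HCl hydrolyses both N,O-aminals (SEM removal), releasing formaldehyde and 2-(trimethylsilyl)ethanol, while the diaryl ether and the methyl ether are inert to dilute acid. Neutralisation with ammonia liberates the free bis-imidazole.

## Compound list

1 | imidazole | c1c[nH]cn1 | starting material
2 | 1-{[2-(trimethylsilyl)ethoxy]methyl}-1H-imidazole (1-SEM-imidazole) | C[Si](C)(C)CCOCn1ccnc1 | intermediate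
3 | 3-(benzyloxy)benzaldehyde | O=Cc1cccc(OCc2ccccc2)c1 | starting material
4 | 2-lithio-1-SEM-imidazole | [Li]c1nccn1COCC[Si](C)(C)C | intermediate
5 | lithium [3-(benzyloxy)phenyl](1-SEM-1H-imidazol-2-yl)methanolate (racemic) | [Li+].[O-]C(c1cccc(OCc2ccccc2)c1)c1nccn1COCC[Si](C)(C)C | intermediate
6 | [3-(benzyloxy)phenyl](1-SEM-1H-imidazol-2-yl)methyl acetate (racemic) | CC(=O)OC(c1cccc(OCc2ccccc2)c1)c1nccn1COCC[Si](C)(C)C | intermediate
7 | 3-[(1-SEM-1H-imidazol-2-yl)methyl]phenol | Oc1cccc(Cc2nccn2COCC[Si](C)(C)C)c1 | intermediate
8 | 1H-imidazole-2-carbaldehyde | O=Cc1ncc[nH]1 | starting material
9 | 1-SEM-1H-imidazole-2-carbaldehyde | O=Cc1nccn1COCC[Si](C)(C)C | intermediate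
10 | 4-methoxy-2-(trimethylsilyl)phenyl trifluoromethanesulfonate | COc1ccc(OS(=O)(=O)C(F)(F)F)c([Si](C)(C)C)c1 | starting material
11 | potassium 3-[(1-SEM-1H-imidazol-2-yl)methyl]phenoxide | [K+].[O-]c1cccc(Cc2nccn2COCC[Si](C)(C)C)c1 | intermediate
12 | 4-methoxybenzyne (4-methoxy-1,2-didehydrobenzene) | COC1=CC#CC=C1 | intermediate
13 | potassium 5-methoxy-2-(3-{[1-SEM-1H-imidazol-2-yl]methyl}phenoxy)phenyl anion (charge at C2 of ring A) | [K+].COc1ccc(Oc2cccc(Cc3nccn3COCC[Si](C)(C)C)c2)[c-]c1 | intermediate
14 | [5-methoxy-2-(3-{[1-SEM-1H-imidazol-2-yl]methyl}phenoxy)phenyl](1-SEM-1H-imidazol-2-yl)methanol (racemic) | COc1ccc(Oc2cccc(Cc3nccn3COCC[Si](C)(C)C)c2)c(C(O)c2nccn2COCC[Si](C)(C)C)c1 | intermediate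
15 | [5-methoxy-2-(3-{[1-SEM-1H-imidazol-2-yl]methyl}phenoxy)phenyl](1-SEM-1H-imidazol-2-yl)methyl acetate (racemic) | COc1ccc(Oc2cccc(Cc3nccn3COCC[Si](C)(C)C)c2)c(C(OC(C)=O)c2nccn2COCC[Si](C)(C)C)c1 | intermediate
16 | 2-{[5-methoxy-2-(3-{[1-SEM-1H-imidazol-2-yl]methyl}phenoxy)phenyl]methyl}-1-SEM-1H-imidazole (bis-SEM-protected target) | COc1ccc(Oc2cccc(Cc3nccn3COCC[Si](C)(C)C)c2)c(Cc2nccn2COCC[Si](C)(C)C)c1 | intermediate
17 | lepidine C, 2-({5-methoxy-2-[3-(1H-imidazol-2-ylmethyl)phenoxy]phenyl}methyl)-1H-imidazole | COc1ccc(Oc2cccc(Cc3ncc[nH]3)c2)c(Cc2ncc[nH]2)c1 | target

## Step count and least certain steps

Total step count: 7. Longest linear sequence: 6 steps (steps 1, 2, 3, 5, 6 and 7, from imidazole); step 4 is a one-step branch from 8.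

**Step 5 (key step, new method).**
- The most likely failure is poor site selectivity when the phenoxide adds across the aryne, because the methoxy group is remote from both aryne carbons and exerts only a weak inductive bias.
- The second is protonation of the aryl anion by the benzylic methylene or by adventitious water before it reaches the aldehyde, which would end the sequence at the two-component stage.
- The third is consumption of the aryne by an imidazole nitrogen or by the product alkoxide.
- A removable halogen director next to C2 would sharpen the site selectivity. It is not used as the fallback because it lengthens the synthesis of the aryne precursor, gives a 2-haloaryl anion that can expel halide, and is still the same untested coupling.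
- Fallback by known chemistry, setting out from 7 and returning at 14: 7 is heated with commercial 2-fluoro-5-methoxybenzaldehyde (COc1ccc(F)c(C=O)c1) and K2CO3 in DMF at about 110 °C. SNAr displacement of the fluoride activated by the ortho formyl group should give 5-methoxy-2-(3-{[1-SEM-1H-imidazol-2-yl]methyl}phenoxy)benzaldehyde F1 as a single regioisomer. Addition of 4, generated from 2 and n-BuLi in THF at −78 °C as in step 2, to F1 followed by aqueous work-up gives 14. This variant needs neither 9 nor 10 and keeps the count at seven steps.

**Step 6.**
- Acylation of the hindered carbinol, flanked by the ortho aryloxy group and the N-SEM imidazole, may be incomplete.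
- The hydrogenolysis of the acetoxy C–O bond at Ca may stall, because the basic nitrogens can occupy the palladium surface and the protonated imidazole disfavours C–O cleavage.
- Fallback with a radical mechanism, setting out from 14 and returning at 16: 14 is treated with NaH, CS2 and MeI in THF to give O-{[5-methoxy-2-(3-{[1-SEM-1H-imidazol-2-yl]methyl}phenoxy)phenyl](1-SEM-1H-imidazol-2-yl)methyl} S-methyl carbonodithioate F2. Bu3SnH and AIBN in toluene at 90 °C should reduce F2 to 16 by a Barton–McCombie chain, which does not depend on ionisation at Ca.

**Step 3.**
- The benzyl ether should cleave easily, but hydrogenolysis of the acetoxy C–O bond next to the imidazole may be slow, giving incomplete deoxygenation.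
- Fallback that brings Cb in at the methylene oxidation level, setting out from 2 and returning at 7: 4, generated from 2 and n-BuLi in THF at −78 °C, is alkylated with commercial 3-(benzyloxy)benzyl bromide (BrCc1cccc(OCc2ccccc2)c1) to give 2-[3-(benzyloxy)benzyl]-1-SEM-1H-imidazole F3. Hydrogenolysis of the benzyl ether alone (H2, 10% Pd/C, EtOH, rt) then gives 7. This alkylation is kept in reserve because the aldehyde addition of step 2 is less prone to halogen–lithium exchange and over-alkylation.

## Further compounds

F1 | step 5 | 5-methoxy-2-(3-{[1-SEM-1H-imidazol-2-yl]methyl}phenoxy)benzaldehyde | COc1ccc(Oc2cccc(Cc3nccn3COCC[Si](C)(C)C)c2)c(C=O)c1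
F2 | step 6 | O-{[5-methoxy-2-(3-{[1-SEM-1H-imidazol-2-yl]methyl}phenoxy)phenyl](1-SEM-1H-imidazol-2-yl)methyl} S-methyl carbonodithioate (racemic) | COc1ccc(Oc2cccc(Cc3nccn3COCC[Si](C)(C)C)c2)c(C(OC(=S)SC)c2nccn2COCC[Si](C)(C)C)c1
F3 | step 3 | 2-[3-(benzyloxy)benzyl]-1-SEM-1H-imidazole | C[Si](C)(C)CCOCn1ccnc1Cc1cccc(OCc2ccccc2)c1
A1 | alternative 1 | pentacarbonyl{[3-(2,2-diethoxyethyl)phenoxy](4,4-diethoxybut-1-en-2-yl)methylidene}chromium | CCOC(Cc1cccc(OC(=[Cr](=C=O)(=C=O)(=C=O)(=C=O)=C=O)C(=C)CC(OCC)OCC)c1)OCC
A2 | alternative 1 | ethyne | C#C
A3 | alternative 1 | 3-(2,2-diethoxyethyl)-4-[3-(2,2-diethoxyethyl)phenoxy]phenol | Oc1ccc(Oc2cccc(CC(OCC)OCC)c2)c(CC(OCC)OCC)c1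
A4 | alternative 2 | 2-iodo-1-(3-iodophenoxy)-4-methoxybenzene | COc1ccc(Oc2cccc(I)c2)c(I)c1
A5 | alternative 2 | 1-SEM-2-(tributylstannyl)-1H-imidazole | CCCC[Sn](CCCC)(CCCC)c1nccn1COCC[Si](C)(C)C
A6 | alternative 2 | carbon monoxide | [C-]#[O+]
A7 | alternative 2 | bis-SEM diketone, [5-methoxy-2-(3-{[1-SEM-1H-imidazol-2-yl]carbonyl}phenoxy)phenyl](1-SEM-1H-imidazol-2-yl)methanone | COc1ccc(Oc2cccc(C(=O)c3nccn3COCC[Si](C)(C)C)c2)c(C(=O)c2nccn2COCC[Si](C)(C)C)c1
A8 | alternative 3 | 2-(chloromethyl)-1-[3-(chloromethyl)phenoxy]-4-methoxybenzene | COc1ccc(Oc2cccc(CCl)c2)c(CCl)c1
A9 | alternative 3 | tert-octyl isocyanide (2-isocyano-2,4,4-trimethylpentane) | [C-]#[N+]C(C)(C)CC(C)(C)C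
A10 | alternative 3 | aminoacetaldehyde dimethyl acetal (2,2-dimethoxyethanamine) | NCC(OC)OC
A11 | alternative 3 | bis(N-tert-octyl-N'-(2,2-dimethoxyethyl)amidine) of the diaryl ether | COc1ccc(Oc2cccc(CC(=NC(C)(C)CC(C)(C)C)NCC(OC)OC)c2)c(CC(=NC(C)(C)CC(C)(C)C)NCC(OC)OC)c1
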